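The twofold-symmetric 16-membered ring is cut at its two identical C1–t5 bonds (quinolizidin-2-one numbering; ring A: N5, C4, C3, C2, C1, C9a; ring B: N5, C6–C9, C9a; tether t1–t5 runs from C9 of one half to C1 of the other). C1 is the only methylene flanking the C2 ketone, C3 being a methyl-bearing methine, so each cut bond is an aldol-condensation bond. In one operation two molecules of a single enantiopure monomer unite head to tail, both C1=t5 alkenes form and the macrocycle closes. The monomer is the 9,9a-cis quinolizidine carrying a C1=C2 trimethylsilyl enol ether and a dimethyl acetal at t5.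

Key step: step 11

**Structure check.** Both halves of 28 are identical, (1R,3S,9S,9aR).
- H9 and H9a are cis.
- On ring A the C1 tether, the C3 methyl and the C9a–C9 bond are all equatorial. The C9 tether is axial on ring B.
- Compounds 23 and 26 carry the same spatial arrangement at C3, C9 and C9a as 28.

**Design points.**
- (a) N5 is a basic tertiary amine and would sequester a catalytic silyl triflate. An excess is therefore used, and N5 is masked in the flask as its N-silylammonium triflate.
- (b) Beta-methoxy ketones do not lose methanol at low temperature, so DBU is added to the same flask.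
- (c) Extreme dilution would starve the bimolecular first union and favour closure of C1 onto its own t5 (8-membered ring). A 5 mM batch is used instead.
- (d) The acetal is installed in step 1 and meets acid only in methanol. Ring A is closed by aza-Michael addition under bicarbonate.
- (e) The ketone is unveiled only while N5 is a carbamate, because NH beta-amino ketones can epimerise at C9a by retro-aza-Michael reaction.
- (f) Copper hydride replaces H2 over palladium, which could move the alkene to C1=C9a (a vinylogous amide) and erase C9a.

Assumption: C3 is epimerisable in every ketone from 22 on; the equatorial 3S epimer is drawn and any 3R material converges in step 12.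

**Step 1**
Reactants: 1 cycloheptene
Product: 4 7,7-dimethoxyheptanal, via hydroperoxy aldehyde 2 (not isolated), via hydroperoxy acetal 3 (not isolated)
Conditions: O3, CH2Cl2/MeOH, −78 °C; TsOH·H2O (cat.), to rt; NaHCO3; Me2S, rt
Reagents that add atoms: ozone [O-][O+]=O; methanol CO
Why: Criegee ozonolysis in methanol leaves one terminus as a free aldehyde and the other as a methoxy hydroperoxide, so acid-catalysed acetalisation marks only the first and Me2S reduction then frees the second (terminus-differentiating ozonolysis of a cycloalkene); no stereocentre is formed.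

**Step 2**
Reactants: 4 7,7-dimethoxyheptanal; 5 SAMP, (S)-1-amino-2-(methoxymethyl)pyrrolidine
Product: 6 (E)-SAMP hydrazone of 4
Conditions: Et2O, 0 °C to rt
Reagents that add atoms: SAMP (5) COC[C@@H]1CCCN1N
Why: Condensation of an unhindered aldehyde with the N-amino auxiliary is fast without acid, which spares the acetal, and should give the E hydrazone (hydrazone formation).

**Step 3**
Reactants: 6 (E)-SAMP hydrazone of 4; 7 1-chloro-3-iodopropane
Product: 9 SAMP hydrazone of (S)-2-(3-chloropropyl)-7,7-dimethoxyheptanal, via lithium azaenolate 8 (not isolated)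
Conditions: LiN(iPr)2, THF, 0 °C; then 7, −100 °C to rt
Reagents that add atoms: 1-chloro-3-iodopropane (7) ClCCCI
Why: Enders SAMP-hydrazone alkylation: the lithium-chelated azaenolate 8 of E(C=C), Z(C–N) geometry is attacked on its unshielded face by the iodide terminus only, which sets C9 as S by the established topicity of the auxiliary and keeps the chloride for ring B.

**Step 4**
Reactants: 9 SAMP hydrazone of (S)-2-(3-chloropropyl)-7,7-dimethoxyheptanal
Product: 10 (S)-2-(3-chloropropyl)-7,7-dimethoxyheptanal
Conditions: O3, CH2Cl2, −78 °C, stopped at the first blue colour; N2 purge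
Reagents that add atoms: ozone [O-][O+]=O
Why: Ozonolytic cleavage of the electron-rich C=N bond is much faster than ozone insertion into the acetal C–H bond and runs under neutral conditions at low temperature, so the alpha-branched aldehyde should be released without epimerisation at C9.

**Step 5**
Reactants: 10 (S)-2-(3-chloropropyl)-7,7-dimethoxyheptanal; 11 (R)-tert-butanesulfinamide
Product: 12 (R-sulfinyl)(E)-N-sulfinyl aldimine of 10
Conditions: Ti(OEt)4, THF, rt
Reagents that add atoms: (R)-tert-butanesulfinamide (11) CC(C)(C)[S@@](=O)N
Why: Ti(OEt)4 acts as a mild Lewis acid and water scavenger (Ellman sulfinimine formation), conditions under which alpha-branched aldehydes keep their configuration and acetals persist.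

**Step 6**
Reactants: 12 N-sulfinyl aldimine; 13 N-methoxy-N-methylacetamide
Product: 15 (3S,4S)-beta-sulfinamido Weinreb amide, via lithium enolate 14 (not isolated)
Conditions: 13, LiN(iPr)2, THF, −78 °C; then 12, −78 °C; aq NH4Cl
Reagents that add atoms: N-methoxy-N-methylacetamide (13) CC(=O)N(C)OC
Why: Mannich-type addition of an amide enolate to an N-sulfinyl aldimine through a six-membered lithium chelate (Zimmerman–Traxler type) delivers carbon to the Si face of the R-sulfinyl imine and sets C9a with the configuration that becomes H9/H9a-cis in ring B, the two near-identical n-alkyl arms on C9 exerting no bias of their own, and diastereomers carried over from step 3 can be removed here by chromatography.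

**Step 7**
Reactants: 15 (3S,4S)-beta-sulfinamido Weinreb amide
Product: 18 N-Boc (2S,3S)-piperidine Weinreb amide, via amine hydrochloride 16 (not isolated), via NH piperidine 17 (not isolated)
Conditions: HCl (4 M in dioxane), MeOH, 0 °C to rt; evaporate; K2CO3, NaI (cat.), MeCN, 50 °C; then Boc2O, rt
Reagents that add atoms: di-tert-butyl dicarbonate CC(C)(C)OC(=O)OC(=O)OC(C)(C)C
Why: Acid methanolysis removes the sulfinyl group while methanol as solvent holds the dimethyl acetal, the freed primary amine closes ring B by iodide-assisted 6-exo-tet displacement of chloride at the amide oxidation level where beta-elimination of nitrogen is not a concern, and carbamate formation in the same flask forestalls beta-lactam formation in step 8; no stereocentre is touched.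

**Step 8**
Reactants: 18 N-Boc (2S,3S)-piperidine Weinreb amide; 19 isopropenylmagnesium bromide
Product: 20 N-Boc (2S,3S)-2-(3-methyl-2-oxobut-3-enyl)piperidine
Conditions: CH2=C(CH3)MgBr, THF, −20 to 0 °C; cold aq NH4Cl
Reagents that add atoms: isopropenylmagnesium bromide (19) CC(=C)[Mg]Br
Why: Weinreb ketone synthesis: the chelated tetrahedral adduct stops at monoaddition and collapses to the isopropenyl ketone only on quench, with carbamate, acetal and both stereocentres inert to the Grignard reagent.

**Step 9**
Reactants: 20 N-Boc (2S,3S)-2-(3-methyl-2-oxobut-3-enyl)piperidine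
Product: 22 (3S,9S,9aS)-9-(5,5-dimethoxypentyl)-3-methylquinolizidin-2-one, via amino enone hydrochloride 21 (not isolated)
Conditions: HCl (4 M in dioxane), MeOH, 0 °C to rt; evaporate; sat. aq NaHCO3/CH2Cl2, rt
Reagents that add atoms: none
Why: Boc cleavage in methanolic HCl (harmless to the acetal) followed by neutralisation releases the secondary amine next to the enone, which closes ring A by 6-endo-trig intramolecular aza-Michael addition to the methylene terminus C4, and protonation alpha to the ketone settles C3 as the equatorial 3S methyl epimer under thermodynamic control.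

**Step 10**
Reactants: 22 (3S,9S,9aS)-9-(5,5-dimethoxypentyl)-3-methylquinolizidin-2-one
Product: 23 (3S,9S,9aR)-9-(5,5-dimethoxypentyl)-3-methyl-2-(trimethylsilyloxy)-3,6,7,8,9,9a-hexahydro-4H-quinolizine
Conditions: Me3SiCl and LiN(iPr)2 premixed (internal quench), THF, −78 °C; Et3N; pentane, cold aq NaHCO3; used crude
Reagents that add atoms: chlorotrimethylsilane C[Si](C)(C)Cl
Why: Kinetic deprotonation with a hindered lithium amide removes a proton from the C1 methylene rather than the C3 methine (as in 2-alkylcyclohexanones) and the chlorosilane already present traps the enolate on oxygen before proton exchange, giving the C1=C2 enol silane (regioselective silyl enol ether formation); C3, C9 and C9a are untouched.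

**Step 11**
Reactants: 23 C1=C2 silyl enol ether acetal (two molecules)
Product: 26 16-membered bis(E-enone) macrocycle, via linear dimer 24 (not isolated), via macrocyclic bis(methoxy ketone) 25 (not isolated)
Conditions: Me3SiOTf (3 equiv per 23), 2,6-di-tert-butyl-4-methylpyridine (1 equiv), CH2Cl2 (5 mM, batch), −78 to −30 °C; then DBU (8 equiv), −30 °C to rt; aq NaHCO3
Reagents that add atoms: none
Why: Proposed new method: Me3SiOTf ionises the t5 dimethyl acetal to a methoxycarbenium ion that is captured at C1 by the C1=C2 enol silane of a second molecule (giving 24), the same event recurs within 24 to give 25, and DBU expels methanol from both beta-methoxy ketones by E1cB to leave 26; the closest known reaction type is the Mukaiyama aldol addition of enol silanes to acetals followed by beta-alkoxy elimination, established for intermolecular and ring-forming cases but not for a head-to-tail cyclodimerisation of an amine-bearing monomer. The 16-membered ring closes in a 16-(enolexo)-exo-trig mode, the C1=C2 bond and the departing C–O bond both lying outside the new ring. No stereocentre is retained from the step: the transient C1 and t5 centres vanish on elimination, the E alkenes drawn are the expected conjugated isomers and their geometry is erased in step 12, while C9 and C9a stay untouched because the endocyclic C9a–N5 bond lies near the nodal plane of the enol ether and cannot fragment. Regioselectivity (C1, not C3) is fixed by the preformed enol silane, head-to-tail union by the one-donor, one-acceptor monomer, and formation of only the twofold-symmetric dimer by the use of a single enantiomer. N5 would tie up a catalytic Lewis acid, so three equivalents are used and N5 is masked in the flask as its N-silylammonium triflate, with the hindered pyridine removing stray TfOH that would protodesilylate 23. Cyclodimer against 8-membered self-closure (C1 onto its own t5) and against oligomer is governed by concentration, hence a 5 mM batch rather than extreme dilution.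

**Step 12**
Reactants: 26 16-membered bis(E-enone) macrocycle
Product: 28 target bis(quinolizidinone) macrocycle (1R,3S,9S,9aR in both halves), via C1-epimeric diketone 27 (not isolated)
Conditions: [(Ph3P)CuH]6, degassed PhMe/H2O, rt; air, Celite; then K2CO3, MeOH, rt
Reagents that add atoms: none
Why: Conjugate reduction with the copper hydride hexamer delivers hydride to t5 and never forms a metal alkyl beta to H9a, so the alkene cannot migrate into conjugation with N5, and carbonate-mediated enolisation then equilibrates C1 and C3 to the all-equatorial ring A arrangement (1R,3S), the axial C1 epimer being destabilised by a syn-diaxial clash with the axial C9 tether (1,4-reduction followed by thermodynamic epimerisation).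

**Compound list**
1 | cycloheptene | C1=CCCCCC1 | starting material
2 | 7-hydroperoxy-7-methoxyheptanal | COC(OO)CCCCCC=O | intermediate
3 | 1,7,7-trimethoxyheptyl hydroperoxide | COC(OO)CCCCCC(OC)OC | intermediate
4 | 7,7-dimethoxyheptanal | COC(OC)CCCCCC=O | intermediate
5 | SAMP, (S)-1-amino-2-(methoxymethyl)pyrrolidine | COC[C@@H]1CCCN1N | starting material
6 | (E)-SAMP hydrazone of 7,7-dimethoxyheptanal | COC[C@@H]1CCCN1/N=C/CCCCCC(OC)OC | intermediate
7 | 1-chloro-3-iodopropane | ClCCCI | starting material
8 | lithium azaenolate of 6, E(C=C) | [Li+].COC[C@@H]1CCCN1[N-]/C=C/CCCCC(OC)OC | intermediate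
9 | (E)-SAMP hydrazone of (S)-2-(3-chloropropyl)-7,7-dimethoxyheptanal | COC[C@@H]1CCCN1/N=C/[C@H](CCCCl)CCCCC(OC)OC | intermediate
10 | (S)-2-(3-chloropropyl)-7,7-dimethoxyheptanal | O=C[C@H](CCCCl)CCCCC(OC)OC | intermediate
11 | (R)-tert-butanesulfinamide | CC(C)(C)[S@@](=O)N | starting material
12 | (R)-N-[(E,2S)-2-(3-chloropropyl)-7,7-dimethoxyheptylidene]-2-methylpropane-2-sulfinamide | CC(C)(C)[S@@](=O)/N=C/[C@H](CCCCl)CCCCC(OC)OC | intermediate
13 | N-methoxy-N-methylacetamide | CC(=O)N(C)OC | starting material
14 | lithium enolate of N-methoxy-N-methylacetamide | [Li+].C=C([O-])N(C)OC | intermediate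
15 | (3S,4S)-3-{[(R)-tert-butylsulfinyl]amino}-4-(3-chloropropyl)-N,9,9-trimethoxy-N-methylnonanamide | CC(C)(C)[S@@](=O)N[C@@H](CC(=O)N(C)OC)[C@H](CCCCl)CCCCC(OC)OC | intermediate
16 | (3S,4S)-3-amino-4-(3-chloropropyl)-N,9,9-trimethoxy-N-methylnonanamide hydrochloride | Cl.N[C@@H](CC(=O)N(C)OC)[C@H](CCCCl)CCCCC(OC)OC | intermediate
17 | 2-[(2S,3S)-3-(5,5-dimethoxypentyl)piperidin-2-yl]-N-methoxy-N-methylacetamide (2,3-cis) | CON(C)C(=O)C[C@@H]1NCCC[C@@H]1CCCCC(OC)OC | intermediate
18 | tert-butyl (2S,3S)-3-(5,5-dimethoxypentyl)-2-{2-[methoxy(methyl)amino]-2-oxoethyl}piperidine-1-carboxylate | CON(C)C(=O)C[C@@H]1N(C(=O)OC(C)(C)C)CCC[C@@H]1CCCCC(OC)OC | intermediate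
19 | isopropenylmagnesium bromide | CC(=C)[Mg]Br | starting material
20 | tert-butyl (2S,3S)-3-(5,5-dimethoxypentyl)-2-(3-methyl-2-oxobut-3-en-1-yl)piperidine-1-carboxylate | CC(=C)C(=O)C[C@@H]1N(C(=O)OC(C)(C)C)CCC[C@@H]1CCCCC(OC)OC | intermediate
21 | 1-[(2S,3S)-3-(5,5-dimethoxypentyl)piperidin-2-yl]-3-methylbut-3-en-2-one hydrochloride | Cl.CC(=C)C(=O)C[C@@H]1NCCC[C@@H]1CCCCC(OC)OC | intermediate
22 | (3S,9S,9aS)-9-(5,5-dimethoxypentyl)-3-methyloctahydro-2H-quinolizin-2-one | C[C@H]1CN2CCC[C@H](CCCCC(OC)OC)[C@@H]2CC1=O | intermediate
23 | (3S,9S,9aR)-9-(5,5-dimethoxypentyl)-3-methyl-2-(trimethylsilyloxy)-3,6,7,8,9,9a-hexahydro-4H-quinolizine (C1=C2 enol silane) | C[C@H]1CN2CCC[C@H](CCCCC(OC)OC)[C@@H]2C=C1O[Si](C)(C)C | intermediate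
24 | linear dimer: C1 of one ketone half bonded to the methoxy-bearing t5 of the second half, which keeps its enol silane; first half keeps its acetal; new C1 and t5 centres undefined | C[C@H]1CN2CCC[C@H](CCCCC(OC)OC)[C@@H]2C(C1=O)C(OC)CCCC[C@H]3CCCN4C[C@H](C)C(O[Si](C)(C)C)=C[C@@H]34 | intermediate
25 | 16-membered bis(beta-methoxy ketone), methoxy on both t5 carbons, C1 and t5 centres undefined | C[C@H]1CN2CCC[C@@H]3CCCCC(OC)C4C(=O)[C@@H](C)CN5CCC[C@H](CCCCC(OC)C(C1=O)[C@@H]32)[C@H]45 | intermediate
26 | 16-membered bis(exocyclic enone), both C1=t5 alkenes E, (3S,9S,9aR) in both halves | C[C@H]1CN2CCC[C@@H]3CCCC/C=C4/C(=O)[C@@H](C)CN5CCC[C@H](CCCC/C=C(/C1=O)[C@@H]32)[C@H]45 | intermediate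
27 | saturated 16-membered diketone, mixture of C1 epimers | C[C@H]1CN2CCC[C@@H]3CCCCCC4C(=O)[C@@H](C)CN5CCC[C@H](CCCCCC(C1=O)[C@@H]32)[C@H]45 | intermediate
28 | target, (1R,3S,9S,9aR) in both halves | C[C@H]1CN2CCC[C@@H]3CCCCC[C@H]4C(=O)[C@@H](C)CN5CCC[C@H](CCCCC[C@@H](C1=O)[C@@H]32)[C@H]45 | target

Total step count: 12. Longest linear sequence: 12 (from cycloheptene).

**Steps most likely to fail**

Step 11. Chain growth to oligomers, self-closure of the monomer to the 8-membered ring, or protodesilylation of the enol silane may outrun cyclodimerisation. The fallback forms the same C1=t5 bonds by olefination, a known way to close macrocycles and to cyclodimerise head to tail.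
- It sets out from 22. Kinetic enolisation with LiN(iPr)2 and trapping with ClP(O)(OEt)2 should give the C1=C2 diethyl enol phosphate F1.
- A second treatment with LiN(iPr)2 induces the known 1,3 oxygen-to-carbon phosphoryl shift, giving the C1 beta-keto phosphonate F2.
- Aqueous HCl in THF unmasks the phosphonate aldehyde F3, kept as its ammonium salt.
- Adding F3 to LiCl and iPr2NEt in MeCN at a few millimolar (Masamune–Roush conditions) should effect a double Horner–Wadsworth–Emmons reaction, which comes back to the route at 26.

Step 12. Hydride transfer from copper may be slowed by the trisubstituted enones held in the macrocycle, or prolonged base contact may open ring A reversibly and erode C9a. The fallback over-reduces and re-oxidises.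
- It sets out from 26. H2 over PtO2 in EtOH saturates both alkenes and both ketones, giving the saturated macrocyclic diol F4.
- Swern oxidation ((COCl)2, DMSO, Et3N) comes back to the route at 27.
- 27 is then equilibrated briefly with K2CO3 in MeOH to 28.

Step 9. After loss of the carbamate, reversible opening of the C9a–N5 bond in the NH amino enone may erode the 9,9a-cis relationship before ring A closes. Methanol or HCl adducts of the enone may also lag behind. The fallback closes ring A by a Mannich reaction in which nitrogen stays protonated.
- It sets out from 18. EtMgBr in THF should give the N-Boc ethyl ketone F5.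
- Methanolic HCl gives the amino ketone hydrochloride F6.
- Heating F6 with paraformaldehyde in MeOH at 50 °C forms the N5=C4 iminium ion, which the C3 enol captures. C1 could only give a four-membered ring, and methanol as solvent keeps the acetal. This comes back to the route at 22.

**Further compounds**
F1 | step 11 | (3S,9S,9aR)-9-(5,5-dimethoxypentyl)-3-methyl-3,6,7,8,9,9a-hexahydro-4H-quinolizin-2-yl diethyl phosphate | C[C@H]1CN2CCC[C@H](CCCCC(OC)OC)[C@@H]2C=C1OP(=O)(OCC)OCC
F2 | step 11 | diethyl [(3S,9S,9aR)-9-(5,5-dimethoxypentyl)-3-methyl-2-oxooctahydro-2H-quinolizin-1-yl]phosphonate, C1 epimers | C[C@H]1CN2CCC[C@H](CCCCC(OC)OC)[C@@H]2C(C1=O)P(=O)(OCC)OCC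
F3 | step 11 | diethyl [(3S,9S,9aR)-3-methyl-2-oxo-9-(5-oxopentyl)octahydro-2H-quinolizin-1-yl]phosphonate, C1 epimers | C[C@H]1CN2CCC[C@H](CCCCC=O)[C@@H]2C(C1=O)P(=O)(OCC)OCC
F4 | step 12 | saturated 16-membered bis(quinolizidin-2-ol), C1 and C2 centres undefined | C[C@H]1CN2CCC[C@@H]3CCCCCC4C(O)[C@@H](C)CN5CCC[C@H](CCCCCC(C1O)[C@@H]32)[C@H]45
F5 | step 9 | tert-butyl (2S,3S)-3-(5,5-dimethoxypentyl)-2-(2-oxobutyl)piperidine-1-carboxylate | CCC(=O)C[C@@H]1N(C(=O)OC(C)(C)C)CCC[C@@H]1CCCCC(OC)OC
F6 | step 9 | 1-[(2S,3S)-3-(5,5-dimethoxypentyl)piperidin-2-yl]butan-2-one hydrochloride | Cl.CCC(=O)C[C@@H]1NCCC[C@@H]1CCCCC(OC)OC
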